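In a closed flask, each molecule of substrate charged is at any moment either still substrate or gone somewhere else, so the useful question is what chance a departed molecule has of being target.

- violet: substrate 0.56 M; gas phase 150 mM (held); the very flask that is asked about, followed so far
- flask: substrate 0.56 M; gas phase 150 mM (held); time 3.0 d

- violet (time / h: target / %, substrate / %): 6.00: 1.5, 98.1; 12.0: 3.2, 95.9; 15.0: 4.3, 91.6; 25.0: 9.1, 85.3; 30.0: 14.6, 82.7

(readings scatter by 1 percentage point)

1. target at 3.0 d, in percent of the substrate charged
2. concentration of dissolved gas in solution at 3.0 d, in percent of saturation

- what was read earlier has a scatter of 1 percentage point, one standard deviation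
- at the start none of the gas phase is in solution

At 30.0 h the violet run has lost 17.3% of its substrate and shows 14.6% target. I call the ratio of these the target share, 84.4% of the substrate gone (the usual term is selectivity), read with the scatter of both readings. My view is that the substrate keeps leaving at its steady pace and the share stays where it now stands. The loss at 3.0 d is then 41.5%, and the target 35.0%. The readings contain no dissolved gas, so I give no figure for sat.

A colleague who made the forecast also extrapolates the substrate loss and from it puts the target near 40%, but then adds to that for the target's own curve, which rose 4.3% up to 15.0 h and 10 percentage points from then to 30.0 h, more in the second stretch than in the first. The forecast says “Some continued acceleration could push it higher” and gives 45% target at 85% of saturation.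

The flask gives 31.7% target and 74.3% of saturation, so my figure stands closer than the forecast's. The forecast's view has its region later: this flask holds 44.6% target at 6.00 d, twice the asked time. With 57% substrate left at 3.0 d, the target share reads 73.7%, lower than the 84.4% carried over.

    gas phase ⇌ dissolved gas, rate k1*(csat - [dissolved gas]) (kL = 0.00120 min⁻¹)
    substrate + dissolved gas ⇌ target (K = 44.0 M⁻¹, k = 0.00130 M⁻¹ min⁻¹)
    substrate → side product (k = 2.00 × 10⁻⁵ min⁻¹)
    target ⇌ isomer of the product (K = 10.0, k = 6.30 × 10⁻⁵ min⁻¹)

For the same flask read at 40 h, the steady pace gives a loss of 23.1%, and the share 84.4% turns that into 19.5% target. The simulation gives 18.8% target with 75.7% substrate left.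

The numbers in the tables were generated by integration for substances that don't exist.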